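Of the G charged, Sunday's flask, the one asked about, holds X 69.8 % at 0.333 h and 19.8 % at 4.00 h. The other 80.2 % stands in forms that were not read.

| flask | G | Q | temperature | remark | time |
|---|---|---|---|---|---|
| Sunday's | 0.014 M | 1.3 equiv | 25 °C | the very flask that is asked about, followed so far |  |
| Monday's | 0.014 M | 0.87 equiv | 31 °C | run made earlier |  |
| flask | 0.014 M | 1.30 equiv | 25 °C |  | 4.0 h |

Sunday's run (percent of the G charged)

| time / h | X / % |
|---|---|
| 0.333 | 69.8 |
| 0.667 | 66.7 |
| 1.50 | 45.2 |
| 4.00 | 19.8 |

Monday's run (percent of the G charged)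

| time / min | X / % |
|---|---|
| 4.00 | 32.4 |
| 8.00 | 44.1 |
| 20.0 | 52.1 |
| 50.0 | 40.8 |

(each reading ± 0.5 percentage points)

- alder: at 4.0 h take out 90 % of the Z then present, then wait 80 min
- ash: change nothing and wait 80 min more
- cedar: at 4.0 h add Q, 50.0 % of the amount charged, then wait 80 min
- larch: at 4.0 h raise the temperature by 15 K, then wait 80 min

- the volume of additions can be left aside

1. X, in percent of the G first charged, at 4.0 h
2. which option adds most X ("none" when 2 percentage points or less is all one gets) (alder / ash / cedar / larch / none)
3. X present, in percent of the G first charged, after ash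
4. X present, in percent of the G first charged, after cedar

Monday's flask looks nearly the same, but it has less Q and is warmer. At 0.87 equiv Q is its limiting reagent, and its highest reading is 52.1 % at 20.0 min, lower than Sunday's 69.8 % at 0.333 h. Both flasks then lose X, and the pace of that loss can be compared:

h = ln 2 · Δt / ln(c_X,a / c_X,b)

Sunday, from 0.667 h to 1.50 h: 1.48 h

Sunday, from 1.50 h to 4.00 h: 2.10 h

Monday, from 20.0 min to 50.0 min: 1.42 h

The late Sunday value is the fall half-life, the time X would take to halve if it kept the pace of that interval. Monday's value, 1.42 h, lies close to Sunday's earlier 1.48 h, and Monday's flask reads 40.8 % at 50.0 min. Sunday's fall half-life grows, so X is not on a plain decay.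

My own reckoning takes 19.8 % for now. Holding the late pace through ash gives 12.7 %, which I treat as a lower edge, since the pace has been slowing. A slowing fall suggests that some X may be coming back, so larch is the option I would try, as a guess: Monday's flask differs from Sunday's in Q as well as in temperature, so its readings are no direct test of warming.

The forecast gives 19.8 %, 13.5 % after ash, 15.3 % after cedar and best none, and it says of larch “faster drain, so worse”; on larch it parts from my reckoning.

The flask gives X 18.8 %, and larch is best, reaching 30.6 %, a gain of 12 percentage points, while ash and cedar both end at 15.6 %.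

G + Q → X + Z (k = 0.129 M⁻¹ s⁻¹, Ea = 41.0 kJ mol⁻¹); G → D (k = 1.69 × 10⁻⁷ s⁻¹, Ea = 116 kJ mol⁻¹); X ⇌ L (K = 3.65, k = 1.49 × 10⁻⁴ s⁻¹, Ea = 88.0 kJ mol⁻¹, ΔH = −67.0 kJ mol⁻¹); X + Z → E (k = 0.00326 M⁻¹ s⁻¹, Ea = 60.0 kJ mol⁻¹); (constants at 25 °C) At 4.00 h L holds 59.8 %, and the relaxation half-life of X and L, 1.01 h, is shorter than 4.0 h. Through ash the fall half-life becomes 4.93 h, longer than Sunday's late 2.10 h. The same flask left to 40.0 h reads X 8.19 %, a fall half-life of 30.0 h.

The runs come from a simulation for substances that don't exist, noise included.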